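**Plan** (atoms numbered as in the target benzofuranone: O-1, C-2, C-3, C-3a, C-4 … C-7a)

1. Cuts, in retrosynthetic order: C-4 carbinol → enone; C-5=C-6 with the C-6 CH2–O ester and C-4–O → vinyl epoxide; C-3 methylene → Mannich step; lactone O–C-7a → acyl group on C-7a (Baeyer–Villiger); then C-6–C-7 and C-3a–C-7a together ([4+2]); last the allene–vinyl bond.
2. Forward: (S)-citronellal → alkyne → propargylic carbonate → vinylallene; an amine-catalysed Diels–Alder reaction with ethyl vinyl ketone closes the carbocycle; Baeyer–Villiger oxidation and lactonisation close the lactone; methylenation, epoxide opening and oxidation/reduction finish.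
3. Enabling feature: in the carbocycle (C-3a to C-7a) the only ring C=C (C-5=C-6) lies between the exocyclic CH2–O carbon on C-6 and the C-4 carbinol. This 2-ene-1,4-dioxygen unit is the 1,4-adduct of an exocyclic s-trans diene (6-methylidene, C-4=C-5), which is what a vinylallene leaves after [4+2] at its vinyl terminus (C-3a) and central allene carbon (C-6). The ring edge C-7/C-7a (CH2–CH–O) is a vinyl ketone.
4. Stereochemistry: the side-chain centre comes from (S)-citronellal. C-3a/C-7a are set by the chiral amine catalyst (endo, cis), made trans by epimerisation next to the ketone and kept by the retentive Baeyer–Villiger step. C-4 is set by CBS reduction. The tetrasubstituted alkene geometry is fixed by the ring.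

Key step: step 8

Remark 1: the (2S,5S) imidazolidinone is assumed to give the facial sense drawn for 14; if the sense is the reverse, the (2R,5R) catalyst is used.
Remark 2: epoxide 24 is drawn as the isomer expected from attack anti to C-3; the other epoxide would give the C-4 epimer of 25 and converge at 26.

**Route**

Step 1
Reactants: 1 (S)-citronellal
Product: 3 (3S)-3,7-dimethyloct-6-en-1-yne, via enol nonaflate 2 (not isolated)
Conditions: nonafluorobutanesulfonyl fluoride, P2-Et phosphazene base, DMF, −30 °C to rt
Reagents that add atoms: none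
Why: One-pot nonaflation–elimination of an enolisable aldehyde gives the terminal alkyne; the stereocentre is β to the aldehyde, is not touched and comes from the chiral pool.

Step 2
Reactants: 3 (3S)-3,7-dimethyloct-6-en-1-yne
Product: 5 (4S)-4,8-dimethylnon-7-en-2-yn-1-ol, via lithium acetylide 4 (not isolated)
Conditions: n-BuLi, THF, −78 °C; then (CH2O)n, −78 °C to rt
Reagents that add atoms: paraformaldehyde (as formaldehyde), C=O
Why: Acetylide addition to formaldehyde (hydroxymethylation); no stereocentre is formed.

Step 3
Reactants: 5 (4S)-4,8-dimethylnon-7-en-2-yn-1-ol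
Product: 6 methyl (4S)-4,8-dimethylnon-7-en-2-yn-1-yl carbonate
Conditions: ClCO2Me, pyridine, CH2Cl2, 0 °C
Reagents that add atoms: methyl chloroformate, COC(=O)Cl
Why: O-acylation gives the propargylic carbonate that later serves as leaving group and internal base source.

Step 4
Reactants: 6 methyl (4S)-4,8-dimethylnon-7-en-2-yn-1-yl carbonate
Product: 8 (4S)-7-hydroxy-4-methylhept-2-yn-1-yl methyl carbonate, via ozonide 7 (not isolated)
Conditions: O3, CH2Cl2, −78 °C; then NaBH4, MeOH, −78 to 0 °C
Reagents that add atoms: ozone, [O-][O+]=O
Why: Ozonolysis with reductive work-up; the trisubstituted alkene reacts with ozone much faster than the internal alkyne, and borohydride reduces the ozonide to the primary alcohol without touching the carbonate.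

Step 5
Reactants: 8 (4S)-7-hydroxy-4-methylhept-2-yn-1-yl methyl carbonate
Product: 9 (4S)-7-[tert-butyl(dimethyl)silyloxy]-4-methylhept-2-yn-1-yl methyl carbonate
Conditions: TBSCl, imidazole, DMF, rt
Reagents that add atoms: tert-butyldimethylsilyl chloride, CC(C)(C)[Si](C)(C)Cl
Why: Silylation of the primary alcohol; the silyl ether survives the basic steps 9, 11 and 12 that an acetate would not.

Step 6
Reactants: 10 methyl but-3-ynoate
Product: 11 methyl (E)-4-(4,4,5,5-tetramethyl-1,3,2-dioxaborolan-2-yl)but-3-enoate
Conditions: pinacolborane, Cp2Zr(H)Cl (5 mol %), CH2Cl2, rt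
Reagents that add atoms: pinacolborane, CC1(C)OBOC1(C)C
Why: Zirconium-catalysed syn hydroboration of the terminal alkyne gives the E-alkenylboronate under neutral conditions that avoid isomerisation to the allenoate.

Step 7
Reactants: 9 propargylic carbonate; 11 alkenylboronate
Product: 12 methyl (3E)-5-[(2S)-5-[tert-butyl(dimethyl)silyloxy]pentan-2-yl]hepta-3,5,6-trienoate
Conditions: Pd(PPh3)4 (5 mol %), THF, 50 °C, no added base
Reagents that add atoms: none
Why: Suzuki–Miyaura coupling of a propargylic carbonate: SN2'-type oxidative addition gives an allenylpalladium species, the released methoxide activates the boronate, and reductive elimination gives the vinylallene with the E-alkene retained; without added base the skipped ester is not conjugated.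

Step 8
Reactants: 12 vinylallene ester; 13 ethyl vinyl ketone (pent-1-en-3-one)
Product: 14 methyl 2-[3-[(2S)-5-[tert-butyl(dimethyl)silyloxy]pentan-2-yl]-4-methylidene-6-propanoylcyclohex-2-en-1-yl]acetate, 1,6-cis (endo adduct), absolute configuration as in its SMILES
Conditions: (2S,5S)-5-benzyl-3-methyl-2-(5-methylfuran-2-yl)imidazolidin-4-one·HClO4 (20 mol %), 13 (3 equiv), EtOH, −30 °C
Reagents that add atoms: none
Why: The secondary amine condenses with 13 to a chiral unsaturated iminium ion, which undergoes a concerted, asynchronous [4+2] cycloaddition with the s-cis diene formed by the vinyl group and the proximal allene double bond of 12; hydrolysis returns the catalyst. The closest known reaction type is the imidazolidinone-catalysed Diels–Alder reaction of simple vinyl ketones with acyclic dienes, combined with the known diene behaviour of vinylallenes. One ring is closed, the cyclohexene, in an intermolecular suprafacial six-centre mode that leaves the distal allene double bond as the exocyclic methylidene. The two new stereocentres form together: their cis relation follows from the endo position of the iminium carbon next to the E-configured diene terminus, and their absolute configuration from shielding of one dienophile face by the benzyl group of the catalyst, which overrides the remote side-chain centre. The selectivity needed is regiochemical, and the substrate secures it: the central allene carbon, para to the alkyl branch and leading to an allyl-stabilised transition state, bonds to the unsubstituted enone carbon, so the acyl-bearing carbon ends next to the carbon carrying the CH2CO2Me arm.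

Step 9
Reactants: 14 cis keto ester
Product: 15 methyl 2-[3-[(2S)-5-[tert-butyl(dimethyl)silyloxy]pentan-2-yl]-4-methylidene-6-propanoylcyclohex-2-en-1-yl]acetate, 1,6-trans
Conditions: DBU (0.3 equiv), CH2Cl2, rt
Reagents that add atoms: none
Why: Base-mediated epimerisation α to the ketone should favour the trans, di-pseudoequatorial isomer; the carbon carrying the ester arm is not acidic and keeps the catalyst-set configuration, and remaining cis isomer can be recycled.

Step 10
Reactants: 15 trans keto ester
Product: 16 methyl 2-[3-[(2S)-5-[tert-butyl(dimethyl)silyloxy]pentan-2-yl]-4-methylidene-6-(propanoyloxy)cyclohex-2-en-1-yl]acetate, 1,6-trans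
Conditions: (Me3SiO)2, SnCl4 (10 mol %), trans-cyclohexane-1,2-diamine (10 mol %), MS 4 Å, CH2Cl2, rt
Reagents that add atoms: bis(trimethylsilyl) peroxide, C[Si](C)(C)OO[Si](C)(C)C
Why: Baeyer–Villiger oxidation under non-epoxidising silyl peroxide conditions; the secondary ring carbon migrates in preference to ethyl and with retention, so the new C–O bond keeps the trans configuration.

Step 11
Reactants: 16 propanoate ester
Product: 18 trans-fused 5-[(2S)-5-[tert-butyl(dimethyl)silyloxy]pentan-2-yl]-6-methylidene-3a,6,7,7a-tetrahydro-1-benzofuran-2(3H)-one (3aR,7aR), via hydroxy ester 17 (not isolated)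
Conditions: K2CO3, MeOH, 0 °C to rt; then PPTS (cat.), toluene, 60 °C
Reagents that add atoms: none
Why: Transesterification frees the secondary alcohol, which then closes the five-membered lactone onto the methyl ester (lactonisation); no stereocentre changes and no other hydroxyl is present to compete.

Step 12
Reactants: 18 lactone
Product: 21 trans-fused 5-[(2S)-5-[tert-butyl(dimethyl)silyloxy]pentan-2-yl]-3,6-dimethylidene-3a,6,7,7a-tetrahydro-1-benzofuran-2(3H)-one, via Mannich base 19 (not isolated), via ammonium iodide 20 (not isolated)
Conditions: LiN(SiMe3)2, THF, −78 °C; Me2N=CH2 I, −78 to 0 °C; then MeI, MeOH, rt; then NaHCO3 (aq), CH2Cl2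
Reagents that add atoms: N,N-dimethylmethyleneiminium iodide (Eschenmoser's salt), C=[N+](C)C.[I-]
Why: Mannich methylenation: the lactone α-carbon is the only enolisable position, and aminomethylation, quaternisation and elimination give the exocyclic methylene, erasing the transient α-centre.

Step 13
Reactants: 21 silyl ether
Product: 22 trans-fused 5-[(2S)-5-hydroxypentan-2-yl]-3,6-dimethylidene-3a,6,7,7a-tetrahydro-1-benzofuran-2(3H)-one
Conditions: HF·pyridine, pyridine, THF, 0 °C
Reagents that add atoms: none
Why: Buffered fluoride desilylation of a primary silyl ether; the diene and the methylene lactone tolerate these conditions.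

Step 14
Reactants: 22 primary alcohol
Product: 23 (4S)-4-(3,6-dimethylidene-2-oxo-2,3,3a,6,7,7a-hexahydro-1-benzofuran-5-yl)pentyl acetate, trans-fused
Conditions: Ac2O, pyridine, DMAP (cat.), CH2Cl2, 0 °C
Reagents that add atoms: acetic anhydride, CC(=O)OC(C)=O
Why: Acetylation of the only hydroxyl group, placed before the C-4 oxygen exists so that no selectivity is needed.

Step 15
Reactants: 23 diene acetate
Product: 24 4,5-epoxide of 23 (oxirane on C-4/C-5, oxygen anti to C-3)
Conditions: mCPBA (1.05 equiv), NaHCO3, CH2Cl2, 0 °C
Reagents that add atoms: 3-chloroperoxybenzoic acid, OOC(=O)c1cccc(Cl)c1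
Why: Prilezhaev epoxidation of the most nucleophilic double bond, the trisubstituted ring alkene; the face is not critical because C-4 is reset in steps 17 and 18.

Step 16
Reactants: 24 vinyl epoxide
Product: 25 C-4 epimer of the target (4-OH trans to C-3)
Conditions: Pd(PPh3)4 (5 mol %), methacrylic acid (1.5 equiv), THF, 0 °C to rt
Reagents that add atoms: methacrylic acid, C=C(C)C(=O)O
Why: Tsuji–Trost-type 1,4-opening: zerovalent palladium ionises the allylic C–O bond of the vinyl epoxide and the carboxylate attacks the unhindered CH2 terminus, giving the tetrasubstituted ring alkene, the primary methacrylate and the free carbinol with the configuration of the epoxide.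

Step 17
Reactants: 25 allylic alcohol
Product: 26 [5-[(2S)-5-acetoxypentan-2-yl]-3-methylidene-2,4-dioxo-2,3,3a,4,7,7a-hexahydro-1-benzofuran-6-yl]methyl 2-methylprop-2-enoate, trans-fused
Conditions: MnO2 (excess), CH2Cl2, rt
Reagents that add atoms: none
Why: Allylic oxidation touches only the C-4 carbinol and converges either C-4 epimer on one enone.

Step 18
Reactants: 26 enone
Product: 27 target, [(3aR,4S,7aR)-5-[(2S)-5-acetoxypentan-2-yl]-4-hydroxy-3-methylidene-2-oxo-2,3,3a,4,7,7a-hexahydro-1-benzofuran-6-yl]methyl 2-methylprop-2-enoate
Conditions: (R)-2-methyl-CBS-oxazaborolidine (0.5 equiv), catecholborane, toluene, −78 °C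
Reagents that add atoms: none
Why: CBS reduction: reagent-controlled 1,2-hydride delivery from the face anti to C-3 (alkenyl side as the large group, matched with the equatorial approach a bulky reductant prefers) should set the carbinol cis to C-3; catecholborane leaves the esters and the ester-conjugated alkenes alone.

**Compound list**

1 | (S)-citronellal, (3S)-3,7-dimethyloct-6-enal | O=CC[C@@H](C)CCC=C(C)C | starting material
2 | (3S)-3,7-dimethylocta-1,6-dien-1-yl nonafluorobutane-1-sulfonate (E/Z mixture) | FC(F)(F)C(F)(F)C(F)(F)C(F)(F)S(=O)(=O)OC=C[C@@H](C)CCC=C(C)C | intermediate (not isolated)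
3 | (3S)-3,7-dimethyloct-6-en-1-yne | C#C[C@@H](C)CCC=C(C)C | intermediate
4 | lithium acetylide of 3 | [Li]C#C[C@@H](C)CCC=C(C)C | intermediate (not isolated)
5 | (4S)-4,8-dimethylnon-7-en-2-yn-1-ol | OCC#C[C@@H](C)CCC=C(C)C | intermediate
6 | methyl (4S)-4,8-dimethylnon-7-en-2-yn-1-yl carbonate | COC(=O)OCC#C[C@@H](C)CCC=C(C)C | intermediate
7 | ozonide of 6 (1,2,4-trioxolane) | COC(=O)OCC#C[C@@H](C)CCC1OOC(C)(C)O1 | intermediate (not isolated)
8 | (4S)-7-hydroxy-4-methylhept-2-yn-1-yl methyl carbonate | COC(=O)OCC#C[C@@H](C)CCCO | intermediate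
9 | (4S)-7-[tert-butyl(dimethyl)silyloxy]-4-methylhept-2-yn-1-yl methyl carbonate | COC(=O)OCC#C[C@@H](C)CCCO[Si](C)(C)C(C)(C)C | intermediate
10 | methyl but-3-ynoate | COC(=O)CC#C | starting material
11 | methyl (E)-4-(4,4,5,5-tetramethyl-1,3,2-dioxaborolan-2-yl)but-3-enoate | COC(=O)C/C=C/B1OC(C)(C)C(C)(C)O1 | intermediate
12 | methyl (3E)-5-[(2S)-5-[tert-butyl(dimethyl)silyloxy]pentan-2-yl]hepta-3,5,6-trienoate | C=C=C([C@@H](C)CCCO[Si](C)(C)C(C)(C)C)/C=C/CC(=O)OC | intermediate
13 | ethyl vinyl ketone (pent-1-en-3-one) | C=CC(=O)CC | starting material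
14 | cis (endo) cycloadduct, keto ester | C=C1C([C@@H](C)CCCO[Si](C)(C)C(C)(C)C)=C[C@@H](CC(=O)OC)[C@@H](C(=O)CC)C1 | intermediate
15 | trans keto ester | C=C1C([C@@H](C)CCCO[Si](C)(C)C(C)(C)C)=C[C@@H](CC(=O)OC)[C@H](C(=O)CC)C1 | intermediate
16 | trans propanoate ester | C=C1C([C@@H](C)CCCO[Si](C)(C)C(C)(C)C)=C[C@@H](CC(=O)OC)[C@H](OC(=O)CC)C1 | intermediate
17 | trans hydroxy ester | C=C1C([C@@H](C)CCCO[Si](C)(C)C(C)(C)C)=C[C@@H](CC(=O)OC)[C@H](O)C1 | intermediate (not isolated)
18 | trans-fused lactone (3aR,7aR), silyl ether | C=C1C([C@@H](C)CCCO[Si](C)(C)C(C)(C)C)=C[C@H]2CC(=O)O[C@@H]2C1 | intermediate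
19 | 3-(dimethylaminomethyl) lactone (C-3 epimers) | C=C1C([C@@H](C)CCCO[Si](C)(C)C(C)(C)C)=C[C@H]2C(CN(C)C)C(=O)O[C@@H]2C1 | intermediate (not isolated)
20 | trimethylammoniomethyl lactone iodide | C=C1C([C@@H](C)CCCO[Si](C)(C)C(C)(C)C)=C[C@H]2C(C[N+](C)(C)C)C(=O)O[C@@H]2C1.[I-] | intermediate (not isolated)
21 | 3,6-dimethylidene lactone, silyl ether | C=C1C([C@@H](C)CCCO[Si](C)(C)C(C)(C)C)=C[C@H]2C(=C)C(=O)O[C@@H]2C1 | intermediate
22 | 3,6-dimethylidene lactone, primary alcohol | C=C1C([C@@H](C)CCCO)=C[C@H]2C(=C)C(=O)O[C@@H]2C1 | intermediate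
23 | 3,6-dimethylidene lactone, acetate | C=C1C([C@@H](C)CCCOC(C)=O)=C[C@H]2C(=C)C(=O)O[C@@H]2C1 | intermediate
24 | 4,5-epoxide of 23 (oxygen anti to C-3) | C=C1C[C@H]2OC(=O)C(=C)[C@@H]2[C@H]3O[C@@]13[C@@H](C)CCCOC(C)=O | intermediate
25 | C-4 epimer of the target | C=C(C)C(=O)OCC1=C([C@@H](C)CCCOC(C)=O)[C@H](O)[C@H]2C(=C)C(=O)O[C@@H]2C1 | intermediate
26 | 4-oxo compound (enone) | C=C(C)C(=O)OCC1=C([C@@H](C)CCCOC(C)=O)C(=O)[C@H]2C(=C)C(=O)O[C@@H]2C1 | intermediate
27 | target | C=C(C)C(=O)OCC1=C([C@@H](C)CCCOC(C)=O)[C@@H](O)[C@H]2C(=C)C(=O)O[C@@H]2C1 | target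

**Totals**

Total step count: 18. Longest linear sequence: 17 (steps 1–5 and 7–18; step 6 is a one-step branch).

**Steps most likely to fail**

Step 10. The peroxide may epoxidise the exocyclic diene, the Lewis acid may move the exocyclic double bond into the ring, or migration in an acyclic ketone may be too slow. The fallback avoids the acyl-to-oxygen exchange by bringing the lactone oxygen in on the dienophile; it sets out from 9 and comes back at 18. But-3-ynoic acid F1 would be transvinylated with vinyl acetate ([Ir(cod)Cl]2, NaOAc, toluene) to ethenyl but-3-ynoate F2 and hydroborated as in step 6 to ethenyl (E)-4-(pinacolboryl)but-3-enoate F3. Coupling with 9 as in step 7 would give the vinylallene vinyl ester F4. Heating F4 (toluene, about 140 °C, BHT) should bring about an intramolecular Diels–Alder reaction that closes carbocycle and lactone together and gives 18. Catalyst control is lost on this path, so 18 would have to be separated from its ring-fusion and facial isomers.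

Step 8. Iminium turnover may be slow with the hindered trisubstituted vinylallene, the acidic medium may isomerise the allene or the product diene, or facial and endo selectivity may erode. The fallback uses a stoichiometric chiral auxiliary under Lewis acid activation; it sets out from 12 and comes back at 14. Cycloaddition of 12 with (S)-3-acryloyl-4-benzyloxazolidin-2-one (Et2AlCl, CH2Cl2, −78 °C; auxiliary antipode chosen to match 14) should give the endo imide F5. Cleavage with LiSEt would give the S-ethyl thioester F6, and Fukuyama coupling (EtZnI, PdCl2(PPh3)2) would give 14 without touching the methyl ester.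

Step 17. The C-3a hydrogen of enone 26 is activated by both the ketone and the methylene lactone, so the exocyclic double bond may migrate into conjugation or C-3a may epimerise on the oxidant surface or on work-up. The fallback avoids the ketone by inverting the carbinol; it sets out from 25 and comes back at 27. Mitsunobu reaction of 25 with formic acid (PPh3, DIAD, THF, 0 °C) should give the inverted formate F7, and mild methanolysis (KHCO3, MeOH, 0 °C) should free 27 while acetate, methacrylate and lactone stay intact. This path serves only the epimer drawn for 25.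

**Further compounds**

F1 | step 10 | but-3-ynoic acid | C#CCC(=O)O
F2 | step 10 | ethenyl but-3-ynoate | C#CCC(=O)OC=C
F3 | step 10 | ethenyl (E)-4-(4,4,5,5-tetramethyl-1,3,2-dioxaborolan-2-yl)but-3-enoate | C=COC(=O)C/C=C/B1OC(C)(C)C(C)(C)O1
F4 | step 10 | ethenyl (3E)-5-[(2S)-5-[tert-butyl(dimethyl)silyloxy]pentan-2-yl]hepta-3,5,6-trienoate | C=C=C([C@@H](C)CCCO[Si](C)(C)C(C)(C)C)/C=C/CC(=O)OC=C
F5 | step 8 | cis (endo) cycloadduct as N-acyl (S)-4-benzyloxazolidin-2-one | C=C1C([C@@H](C)CCCO[Si](C)(C)C(C)(C)C)=C[C@@H](CC(=O)OC)[C@@H](C(=O)N2[C@@H](Cc3ccccc3)COC2=O)C1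
F6 | step 8 | cis cycloadduct as S-ethyl thioester | C=C1C([C@@H](C)CCCO[Si](C)(C)C(C)(C)C)=C[C@@H](CC(=O)OC)[C@@H](C(=O)SCC)C1
F7 | step 17 | 4-O-formate of the target | C=C(C)C(=O)OCC1=C([C@@H](C)CCCOC(C)=O)[C@@H](OC=O)[C@H]2C(=C)C(=O)O[C@@H]2C1
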